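The numbers are those of an exercise.

- At early times the question for the next run is already open: can the enzyme be cut from 2.0 µM to 0.800 µM, with the flask still read at 20 s?

solid substrate 10 mM; enzyme 2.0 µM; time 20 s

    starting material + enzyme ⇌ complex (K1 = 100 L mol⁻¹, k1 = 6.00 × 10⁶ L mol⁻¹ s⁻¹)
    complex → enzyme + target (k2 = 231 s⁻¹)
    solid substrate ⇌ starting material, rate k3*(cs3 - [starting material]) while solid is left; crystals form when [starting material] > cs3 (cs3 = 4.3 mM, k3 = 3.63 s⁻¹)

- given per volume of solution although it is solid: solid substrate
- at the start none of the solid substrate is in solution
- what has only dissolved of solid substrate counts as not reacted
- the reaction counts as stopped when no species that holds the solid substrate changes by six tenths of a point or more over the second half of the time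
- starting material means what is dissolved; the solid is not counted in it
- run time (flask): 20 s

1. which holds at 20 s: what has brought the reaction to rest, or that it has not come to rest (for what has run out or reacted, a solid counts together with what of it has only dissolved) (all of the solid substrate has reacted / no working catalyst is left / it is still moving / forward and back rates have come level)
2. part of the solid substrate that has turned into other species by 20 s (what has only dissolved does not count)
3. the target standing at 20 s, as a percentage of the solid substrate charged
4. the starting material standing at 20 s, as a percentage of the solid substrate charged

- From a bare solution the solid dissolves at up to 15.6 mM s⁻¹, while the enzyme can use at most 0.462 mM s⁻¹. Because dissolving is far faster, we freeze the starting material at its solubility of 4.3 mM.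
- Complex falls back at 60000 s⁻¹ and goes on to target at 231 s⁻¹. Their sum divided by 6.00 × 10⁶ L mol⁻¹ s⁻¹ gives a half-saturation level (the Michaelis constant) of 10.0 mM.
- Enzyme charge times 231 s⁻¹ times solubility, over the half-saturation level plus solubility, gives 0.139 mM s⁻¹. We call this the plateau rate, the rate of target formation while solid is left and the starting material stays at its solubility.
- Solid beyond the solubility lasts 41.1 s at this rate, longer than the 20 s run, so we commit to a flask still moving at the reading.
- Our reckoning gives target at 27.7% of the charge, and conversion practically the same, because complex can hold at most 2.0 µM, far less than the 2.78 mM of target. Starting material sits below solubility by the plateau rate over 3.63 s⁻¹, which gives 42.6%.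
- The solid charge does not enter the plateau rate, but the enzyme charge does, in direct proportion. We therefore leave the solid as it is and judge the enzyme cut by this rate.
- The forecast says it is still moving, with conversion 27.2%, target 27.2% and starting material 42.6%, on the ground that “Dissolution is far faster than the enzyme”. Our target figure stands above its figure by 0.51 percentage points.
- In the flask, it is still moving, with conversion 27.2%, target 27.2% and starting material 42.6%.
- At 20.0 s this flask makes starting material and uses it up at a ratio of 1.00, with solid standing at 30.1% of the charge, and its target gain averaged over the run is 0.136 mM s⁻¹ against a plateau rate of 0.139 mM s⁻¹. In the neighbour flask with 0.800 µM of enzyme, the plateau rate scales to 0.0556 mM s⁻¹, which over 20 s makes 11.1% of the charge, and that flask holds 10.9% of target.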